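## Retrosynthetic overview
1. Feature: ring A carries a 3-methylbut-2-enyl group at C8, para to O5. Ring B carries a 2-methylbut-3-en-2-yl group at C5', ortho to O4'. A prenyl group on O5 reaches the first position and connectivity after two [3,3] shifts; one on O4' reaches the second after a single shift.
2. Target 19 ⇒ (MOM removal) 18 ⇒ (C8–C1'' and C5'–CMe2 cut together: Claisen–Cope on ring A, Claisen on ring B) bis(O-prenyl) flavanone 13.
3. 13 ⇒ (C2–C1', asymmetric Rh 1,4-addition, sets 2S) chromone 6 + boronic acid 12.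
4. 6 ⇒ phloroacetophenone 1 (4-O-MOM, 2-O-prenyl, one carbon from DMF-DMA). 12 ⇒ 4-bromoresorcinol 7 (O-prenyl para to Br, O-MOM ortho to Br, Br→B).
5. Ring order: rings A and B are bought. Ring C is closed as a pyranone in step 3 and saturated at C2–C3 in step 7. No ring is formed after that.

Key step: step 8

Assumption: the (S)-configured biaryl bisphosphine is taken to deliver the aryl group to the Re face of C2, the sense that (S)-BINAP-type ligands show with cyclic enones. The sense is to be checked by CD on 13, and the (R)-ligand is used if it is reversed.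

## Route

Step 1
Reactants: 1 2,4,6-trihydroxyacetophenone (dried)
Product: 2 1-[2,6-dihydroxy-4-(methoxymethoxy)phenyl]ethanone
Conditions: MOMCl (1.0 equiv), K2CO3, acetone, 0 °C → rt
Reagents that add atoms: chloromethyl methyl ether (MOMCl), COCCl
Why: Williamson-type O-alkylation in which the 4-OH, para to the acetyl group and free of its hydrogen bond, is the most acidic and accessible hydroxyl, so one equivalent of MOMCl should go there and leave the symmetric 2,6-diol (bis-ether removed by chromatography).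

Step 2
Reactants: 2 1-[2,6-dihydroxy-4-(methoxymethoxy)phenyl]ethanone; 3 prenyl bromide (1-bromo-3-methylbut-2-ene)
Product: 4 1-[2-hydroxy-4-(methoxymethoxy)-6-(3-methylbut-2-enyloxy)phenyl]ethanone
Conditions: K2CO3, acetone, 40 °C
Reagents that add atoms: none
Why: Williamson ether synthesis on two equivalent hydroxyls, where the hydroxyl left after the first alkylation is locked in a hydrogen bond to the ketone and resists a second one, and a weak base in acetone favours O- over C-prenylation.

Step 3
Reactants: 4 1-[2-hydroxy-4-(methoxymethoxy)-6-(3-methylbut-2-enyloxy)phenyl]ethanone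
Product: 6 7-(methoxymethoxy)-5-(3-methylbut-2-enyloxy)-4H-chromen-4-one, via enaminone 5 (not isolated)
Conditions: Me2NCH(OMe)2, PhMe, 90 °C; evaporate; AcOH, 60 °C
Reagents that add atoms: N,N-dimethylformamide dimethyl acetal (DMF-DMA), COC(OC)N(C)C
Why: Enaminone chromone synthesis, in which condensation at the acetyl CH3 gives the vinylogous amide, the weak acid triggers 6-endo oxa-Michael addition of the phenol with loss of dimethylamine, and acetic acid is too weak to cleave the aryl MOM or prenyl ether.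

Step 4
Reactants: 7 4-bromoresorcinol; 3 prenyl bromide
Product: 8 2-bromo-5-(3-methylbut-2-enyloxy)phenol
Conditions: K2CO3 (1.0 equiv), acetone, rt
Reagents that add atoms: none
Why: Williamson ether synthesis in which the hydroxyl para to bromine is unhindered and gives the more nucleophilic phenoxide, so it should be alkylated in preference to the one ortho to bromine (regioisomer and bis-ether removed by chromatography).

Step 5
Reactants: 8 2-bromo-5-(3-methylbut-2-enyloxy)phenol
Product: 9 1-bromo-2-(methoxymethoxy)-4-(3-methylbut-2-enyloxy)benzene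
Conditions: MOMCl, K2CO3, acetone, rt
Reagents that add atoms: chloromethyl methyl ether (MOMCl), COCCl
Why: Williamson-type O-alkylation of the only remaining phenol with a small, very reactive electrophile that is not hampered by the ortho bromine.

Step 6
Reactants: 9 1-bromo-2-(methoxymethoxy)-4-(3-methylbut-2-enyloxy)benzene
Product: 12 [2-(methoxymethoxy)-4-(3-methylbut-2-enyloxy)phenyl]boronic acid, via aryllithium 10 (not isolated), via lithium triisopropoxyborate 11 (not isolated)
Conditions: n-BuLi, THF, −78 °C; B(Oi-Pr)3, −78 → 0 °C; sat. aq NH4Cl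
Reagents that add atoms: triisopropyl borate, CC(C)OB(OC(C)C)OC(C)C; water, O
Why: Bromine–lithium exchange followed by electrophilic borylation, where exchange at −78 °C is far faster than deprotonation of the allylic OCH2, the ortho MOM oxygen stabilises the aryllithium, and the near-neutral quench spares the MOM group and limits protodeboronation.

Step 7
Reactants: 6 7-(methoxymethoxy)-5-(3-methylbut-2-enyloxy)-4H-chromen-4-one; 12 [2-(methoxymethoxy)-4-(3-methylbut-2-enyloxy)phenyl]boronic acid (2.5 equiv)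
Product: 13 (2S)-7-(methoxymethoxy)-2-[2-(methoxymethoxy)-4-(3-methylbut-2-enyloxy)phenyl]-5-(3-methylbut-2-enyloxy)chroman-4-one
Conditions: [Rh(OH)(cod)]2 (2.5 mol %), (S)-MeO-F12-BIPHEP (5.5 mol %), CH2Cl2/H2O, 30 °C
Reagents that add atoms: none
Why: Hayashi–Miyaura asymmetric 1,4-addition, in which the aryl–Rh(I) species inserts the C2=C3 bond, the electron-poor C2-symmetric bisphosphine blocks the Si face so that the aryl group reaches the Re face of C2 and sets 2S, and base-free protonolysis of the Rh enolate by water avoids retro-oxa-Michael opening.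

Step 8
Reactants: 13 (2S)-7-(methoxymethoxy)-2-[2-(methoxymethoxy)-4-(3-methylbut-2-enyloxy)phenyl]-5-(3-methylbut-2-enyloxy)chroman-4-one
Product: 18 (2S)-5-hydroxy-2-[4-hydroxy-2-(methoxymethoxy)-5-(2-methylbut-3-en-2-yl)phenyl]-7-(methoxymethoxy)-8-(3-methylbut-2-enyl)chroman-4-one, via C6 dienone 14 (not isolated), via C8 dienone 15 (not isolated), via half-rearranged 8-prenyl flavanone 16 (not isolated), via ring B dienone 17 (not isolated)
Conditions: Eu(fod)3 (30 mol %), dry degassed PhCl, Ar, 85 °C, then 130 °C (sealed tube); ee of 18 checked by chiral HPLC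
Reagents that add atoms: none
Why: Eu(III) binds the C4 carbonyl and O5 of 13 and loosens the O5–CH2 bond, so a first aromatic Claisen [3,3] shift puts the C5 unit, inverted, on C6 (14), a Cope [3,3] shift across C6–C7=C8 carries it to C8 with normal prenyl connectivity (15, new bond C8–C1''), and tautomerisation gives the chelated 5-phenol 16. At the higher temperature the 4'-O-prenyl ether makes one ortho-Claisen shift to C5' (17, new bond C5'–CMe2), and since an onward Cope shift could only reach the substituted C1', where no proton can be lost, 17 enolises and the group stays a 1,1-dimethylallyl group in 18. The closest known reactions are the Eu(fod)3-promoted para-Claisen–Cope rearrangement of 5-O-prenyl flavonoids and the ortho-Claisen rearrangement of 4-prenyloxy resorcinol ethers to 1,1-dimethylallyl phenols, which here merely share one flask. No ring is closed and no lasting stereocentre is made, because the sp3 ring carbons of 14, 15 and 17 vanish on aromatisation and C2 is a spectator. C8 over C6 is needed and should follow from the aprotic medium, which slows enolisation of 14, and from the strain of the tertiary group wedged between the Eu-bound C5 carbonyl and the C7 OMOM group, which speeds the Cope step, while C5' over C3' follows from the crowding of C3' between O2' and O4' and from activation of C5' by the para O2'. The medium is kept dry, neutral and free of base so that C2–O1 does not open, and O7 stays blocked so that the new prenyl group cannot cyclise onto it.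

Step 9
Reactants: 18 (2S)-5-hydroxy-2-[4-hydroxy-2-(methoxymethoxy)-5-(2-methylbut-3-en-2-yl)phenyl]-7-(methoxymethoxy)-8-(3-methylbut-2-enyl)chroman-4-one
Product: 19 (2S)-2-[2,4-dihydroxy-5-(2-methylbut-3-en-2-yl)phenyl]-5,7-dihydroxy-8-(3-methylbut-2-enyl)chroman-4-one (AChE-IN-17)
Conditions: HCl (1 M in MeOH), 0 °C → rt, stopped at full conversion
Reagents that add atoms: none
Why: Acid-catalysed transacetalisation of the two aryl MOM ethers to methanol, which at this acidity and temperature should leave both alkenes unprotonated and, being free of base, avoids E1cB opening of ring C at C2.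

## Compound list
1 | 2,4,6-trihydroxyacetophenone | CC(=O)c1c(O)cc(O)cc1O | starting material
2 | 1-[2,6-dihydroxy-4-(methoxymethoxy)phenyl]ethanone | CC(=O)c1c(O)cc(OCOC)cc1O | intermediate
3 | prenyl bromide (1-bromo-3-methylbut-2-ene) | CC(C)=CCBr | starting material
4 | 1-[2-hydroxy-4-(methoxymethoxy)-6-(3-methylbut-2-enyloxy)phenyl]ethanone | CC(=O)c1c(O)cc(OCOC)cc1OCC=C(C)C | intermediate
5 | (E)-3-(dimethylamino)-1-[2-hydroxy-4-(methoxymethoxy)-6-(3-methylbut-2-enyloxy)phenyl]prop-2-en-1-one | CN(C)/C=C/C(=O)c1c(O)cc(OCOC)cc1OCC=C(C)C | intermediate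
6 | 7-(methoxymethoxy)-5-(3-methylbut-2-enyloxy)-4H-chromen-4-one | O=c1ccoc2cc(OCOC)cc(OCC=C(C)C)c12 | intermediate
7 | 4-bromoresorcinol | Oc1ccc(Br)c(O)c1 | starting material
8 | 2-bromo-5-(3-methylbut-2-enyloxy)phenol | CC(C)=CCOc1ccc(Br)c(O)c1 | intermediate
9 | 1-bromo-2-(methoxymethoxy)-4-(3-methylbut-2-enyloxy)benzene | CC(C)=CCOc1ccc(Br)c(OCOC)c1 | intermediate
10 | [2-(methoxymethoxy)-4-(3-methylbut-2-enyloxy)phenyl]lithium | [Li]c1ccc(OCC=C(C)C)cc1OCOC | intermediate
11 | lithium [2-(methoxymethoxy)-4-(3-methylbut-2-enyloxy)phenyl]triisopropoxyborate | [Li+].CC(C)O[B-](OC(C)C)(OC(C)C)c1ccc(OCC=C(C)C)cc1OCOC | intermediate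
12 | [2-(methoxymethoxy)-4-(3-methylbut-2-enyloxy)phenyl]boronic acid | CC(C)=CCOc1ccc(B(O)O)c(OCOC)c1 | intermediate
13 | (2S)-7-(methoxymethoxy)-2-[2-(methoxymethoxy)-4-(3-methylbut-2-enyloxy)phenyl]-5-(3-methylbut-2-enyloxy)chroman-4-one | CC(C)=CCOc1cc(OCOC)c([C@@H]2CC(=O)c3c(OCC=C(C)C)cc(OCOC)cc3O2)cc1 | intermediate
14 | ring A ortho-dienone: (2S)-6-(2-methylbut-3-en-2-yl)-2,3-dihydrochromene-4,5(6H)-dione, C7 OMOM, ring B as in 13, C6 unassigned | CC(C)=CCOc1cc(OCOC)c([C@@H]2CC(=O)C3=C(O2)C=C(OCOC)C(C(C)(C)C=C)C3=O)cc1 | intermediate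
15 | ring A para-dienone: (2S)-8-(3-methylbut-2-enyl)-2,3-dihydrochromene-4,5(8H)-dione, C7 OMOM, ring B as in 13, C8 unassigned | CC(C)=CCOc1cc(OCOC)c([C@@H]2CC(=O)C3=C(O2)C(CC=C(C)C)C(OCOC)=CC3=O)cc1 | intermediate
16 | (2S)-5-hydroxy-7-(methoxymethoxy)-2-[2-(methoxymethoxy)-4-(3-methylbut-2-enyloxy)phenyl]-8-(3-methylbut-2-enyl)chroman-4-one | CC(C)=CCOc1cc(OCOC)c([C@@H]2CC(=O)c3c(O)cc(OCOC)c(CC=C(C)C)c3O2)cc1 | intermediate
17 | ring B ortho-dienone: ring A as in 16, ring B a cyclohexa-2,4-dienone with C4'=O and H plus 2-methylbut-3-en-2-yl on C5' (unassigned) | O=C1C=C(OCOC)C([C@@H]2CC(=O)c3c(O)cc(OCOC)c(CC=C(C)C)c3O2)=CC1C(C)(C)C=C | intermediate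
18 | (2S)-5-hydroxy-2-[4-hydroxy-2-(methoxymethoxy)-5-(2-methylbut-3-en-2-yl)phenyl]-7-(methoxymethoxy)-8-(3-methylbut-2-enyl)chroman-4-one | C=CC(C)(C)c1cc([C@@H]2CC(=O)c3c(O)cc(OCOC)c(CC=C(C)C)c3O2)c(OCOC)cc1O | intermediate
19 | (2S)-2-[2,4-dihydroxy-5-(2-methylbut-3-en-2-yl)phenyl]-5,7-dihydroxy-8-(3-methylbut-2-enyl)chroman-4-one (AChE-IN-17) | C=CC(C)(C)c1cc([C@@H]2CC(=O)c3c(O)cc(O)c(CC=C(C)C)c3O2)c(O)cc1O | target

## Step count
Total step count: 9.
Longest linear sequence: 6 steps (1→2→4→6→13→18→19, and equally 7→8→9→12→13→18→19).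

## Steps most likely to fail

**Step 8.**
- The ring B shift may need a temperature at which the C2–O1 bond opens and recloses, which would erode the ee.
- Enolisation at C6 may outrun the Cope shift.
- Prenyl may be lost as isoprene.
- The Eu centre may be tied up by the chelating 5-hydroxy ketone formed in the first half.

The fallback uncouples the two shifts and does the ring B shift on an achiral building block. It sets out from bromide 9 and chromone 6 and comes back to the route at 19.

Bromide 9 has no stereocentre to lose and is heated in N,N-diethylaniline at about 190 °C. The ortho-Claisen shift should give 4-bromo-5-(methoxymethoxy)-2-(2-methylbut-3-en-2-yl)phenol F1. NaH and MOMCl in DMF give 1-bromo-2,4-bis(methoxymethoxy)-5-(2-methylbut-3-en-2-yl)benzene F2.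

n-BuLi and then B(Oi-Pr)3, as in step 6, lead through the aryllithium F3 and the lithium triisopropoxyborate F4 to the boronic acid F5. Rh-catalysed addition of F5 to 6, as in step 7, gives the (2S)-5-prenyloxy-7,2',4'-tris(MOM) flavanone F6.

F6 needs only the ring A rearrangement. Eu(fod)3 in CHCl3 or PhCl at 60–85 °C takes it through the C6 dienone F7 and the C8 dienone F8 to the 7,2',4'-tris-MOM ether of the target F9. HCl in MeOH, as in step 9, then gives 19.

**Step 7.**
- Insertion may be slow, because the boronic acid is ortho-substituted, electron-rich and prone to protodeboronation, and the chromone is electron-rich.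
- Facial selectivity may be poor.
- The metal enolate may open ring C.

The fallback makes the racemic flavanone by the chalcone route and resolves it kinetically. It sets out from acetophenone 4 and prenyl bromide 3 and comes back at 13.

Commercial 2,4-dihydroxybenzaldehyde F10 is alkylated with 3 (K2CO3, acetone) at the non-chelated 4-OH to give 2-hydroxy-4-(3-methylbut-2-enyloxy)benzaldehyde F11. MOMCl and K2CO3 give 2-(methoxymethoxy)-4-(3-methylbut-2-enyloxy)benzaldehyde F12. Claisen–Schmidt condensation of F12 with 4 (KOH, EtOH, rt) gives the (E)-2'-hydroxychalcone F13, and NaOAc in refluxing EtOH closes it to the racemic flavanone F14.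

Noyori–Ikariya transfer hydrogenation follows, with RuCl[(R,R)-TsDPEN](p-cymene) and HCO2H/Et3N in EtOAc, run to about half conversion. It is expected to reduce the (2R)-ketone faster to the cis-(2R,4R)-flavan-4-ol F15. Unreacted (2S)-ketone 13 is then separated by chromatography.

**Step 9.**
- Acid may ionise the C2–O1 bond, which is a 2,4-dioxygenated benzylic aryl ether. This would erode the ee or lead to capture by methanol.
- Acid may also drive cyclisation of the freed 7-OH onto the prenyl group, or of the 4'-OH onto the vinyl group.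

The fallback replaces protic acid by a protecting-group exchange followed by fluoride. It sets out from 18 and comes back at 19.

TESOTf and 2,2'-bipyridyl in CH2Cl2 at 0 °C convert aryl MOM ethers directly into aryl TES ethers. Excess reagent should also silylate the two free phenols, which gives the 5,7,2',4'-tetrakis(triethylsilyl) ether F16. Et3N·3HF in THF at 0 °C then frees all four phenols under weakly acidic, non-ionising conditions to give 19.

## Further compounds
F1 | step 8 | 4-bromo-5-(methoxymethoxy)-2-(2-methylbut-3-en-2-yl)phenol | C=CC(C)(C)c1cc(Br)c(OCOC)cc1O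
F2 | step 8 | 1-bromo-2,4-bis(methoxymethoxy)-5-(2-methylbut-3-en-2-yl)benzene | C=CC(C)(C)c1cc(Br)c(OCOC)cc1OCOC
F3 | step 8 | [2,4-bis(methoxymethoxy)-5-(2-methylbut-3-en-2-yl)phenyl]lithium | [Li]c1cc(C(C)(C)C=C)c(OCOC)cc1OCOC
F4 | step 8 | lithium [2,4-bis(methoxymethoxy)-5-(2-methylbut-3-en-2-yl)phenyl]triisopropoxyborate | [Li+].CC(C)O[B-](OC(C)C)(OC(C)C)c1cc(C(C)(C)C=C)c(OCOC)cc1OCOC
F5 | step 8 | [2,4-bis(methoxymethoxy)-5-(2-methylbut-3-en-2-yl)phenyl]boronic acid | OB(O)c1cc(C(C)(C)C=C)c(OCOC)cc1OCOC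
F6 | step 8 | (2S)-2-[2,4-bis(methoxymethoxy)-5-(2-methylbut-3-en-2-yl)phenyl]-7-(methoxymethoxy)-5-(3-methylbut-2-enyloxy)chroman-4-one | C=CC(C)(C)c1cc([C@@H]2CC(=O)c3c(OCC=C(C)C)cc(OCOC)cc3O2)c(OCOC)cc1OCOC
F7 | step 8 | ring A ortho-dienone from F6 (2-methylbut-3-en-2-yl and H on C6, C5=O) | C=CC(C)(C)c1cc([C@@H]2CC(=O)C3=C(O2)C=C(OCOC)C(C(C)(C)C=C)C3=O)c(OCOC)cc1OCOC
F8 | step 8 | ring A para-dienone from F6 (3-methylbut-2-enyl and H on C8, C5=O) | C=CC(C)(C)c1cc([C@@H]2CC(=O)C3=C(O2)C(CC=C(C)C)C(OCOC)=CC3=O)c(OCOC)cc1OCOC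
F9 | step 8 | (2S)-2-[2,4-bis(methoxymethoxy)-5-(2-methylbut-3-en-2-yl)phenyl]-5-hydroxy-7-(methoxymethoxy)-8-(3-methylbut-2-enyl)chroman-4-one | C=CC(C)(C)c1cc([C@@H]2CC(=O)c3c(O)cc(OCOC)c(CC=C(C)C)c3O2)c(OCOC)cc1OCOC
F10 | step 7 | 2,4-dihydroxybenzaldehyde (commercial) | O=Cc1ccc(O)cc1O
F11 | step 7 | 2-hydroxy-4-(3-methylbut-2-enyloxy)benzaldehyde | CC(C)=CCOc1ccc(C=O)c(O)c1
F12 | step 7 | 2-(methoxymethoxy)-4-(3-methylbut-2-enyloxy)benzaldehyde | CC(C)=CCOc1ccc(C=O)c(OCOC)c1
F13 | step 7 | (E)-1-[2-hydroxy-4-(methoxymethoxy)-6-(3-methylbut-2-enyloxy)phenyl]-3-[2-(methoxymethoxy)-4-(3-methylbut-2-enyloxy)phenyl]prop-2-en-1-one | CC(C)=CCOc1ccc(/C=C/C(=O)c2c(O)cc(OCOC)cc2OCC=C(C)C)c(OCOC)c1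
F14 | step 7 | racemic 7-(methoxymethoxy)-2-[2-(methoxymethoxy)-4-(3-methylbut-2-enyloxy)phenyl]-5-(3-methylbut-2-enyloxy)chroman-4-one | CC(C)=CCOc1ccc(C2CC(=O)c3c(OCC=C(C)C)cc(OCOC)cc3O2)c(OCOC)c1
F15 | step 7 | (2R,4R)-7-(methoxymethoxy)-2-[2-(methoxymethoxy)-4-(3-methylbut-2-enyloxy)phenyl]-5-(3-methylbut-2-enyloxy)chroman-4-ol | CC(C)=CCOc1ccc([C@H]2C[C@@H](O)c3c(OCC=C(C)C)cc(OCOC)cc3O2)c(OCOC)c1
F16 | step 9 | (2S)-2-[5-(2-methylbut-3-en-2-yl)-2,4-bis(triethylsilyloxy)phenyl]-8-(3-methylbut-2-enyl)-5,7-bis(triethylsilyloxy)chroman-4-one | C=CC(C)(C)c1cc([C@@H]2CC(=O)c3c(O[Si](CC)(CC)CC)cc(O[Si](CC)(CC)CC)c(CC=C(C)C)c3O2)c(O[Si](CC)(CC)CC)cc1O[Si](CC)(CC)CC
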